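Thielavin Z8 is cut at the ring B C1–C(=O)–O–ring A linkage, the carbonyl carbon coming from carbon monoxide. The plan exploits that ring B C1 is the only hydrogen-bearing ring carbon of a 2,4,5-trimethylresorcinol nucleus. One monobenzyl ether therefore serves twice: as the ring A nucleophile and, after iodination at that carbon and acylation by the ring C acid, as the ring B electrophile. A single palladium-catalysed operation joins aryl iodide, CO and the hindered phenol, forming the C1–C(=O) and C(=O)–O bonds. The precursor is the tri-O-benzyl C–B depside carrying iodine at ring B C1.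

Key step: step 9

Remark: the target has no stereocentre and the aryl ester axes are assumed to rotate freely, so no stereodescriptor is needed. In rings B and C the carbon bearing the carboxyl is C1 and the oxygens sit on C2 and C4.

Step 1
Reactants: 1 atraric acid (methyl 2,4-dihydroxy-3,6-dimethylbenzoate); 2 dichloromethyl methyl ether
Product: 4 methyl 5-formyl-2,4-dihydroxy-3,6-dimethylbenzoate, via aryl(chloro)methyl methyl ether 3 (not isolated)
Conditions: Cl2CHOMe, TiCl4, CH2Cl2, 0 °C to rt; then 1 M aq. HCl
Reagents that add atoms: dichloromethyl methyl ether 2, COC(Cl)Cl; water, O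
Why: Rieche formylation, in which the TiCl4-activated dichloromethyl ether attacks C5, the only unsubstituted ring carbon (ortho to the C4 hydroxyl, para to the C2 hydroxyl), and aqueous work-up hydrolyses chloro ether 3 to the aldehyde.

Step 2
Reactants: 4 methyl 5-formyl-2,4-dihydroxy-3,6-dimethylbenzoate
Product: 6 methyl 2,4-dihydroxy-3,5,6-trimethylbenzoate, via benzylic alcohol 5 (not isolated)
Conditions: H2 (3 bar), 10% Pd/C, AcOH, cat. HCl, rt
Reagents that add atoms: none
Why: Catalytic hydrogenation followed by benzylic hydrogenolysis, in which the salicylaldehyde-type carbonyl is reduced to alcohol 5 and its C–O bond is cleaved easily because the ortho and para oxygens stabilise the benzylic cation; this is the classical formylation–reduction way of C-methylating orsellinates and leaves ester and ring untouched.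

Step 3
Reactants: 6 methyl 2,4-dihydroxy-3,5,6-trimethylbenzoate (first portion)
Product: 8 2,4,5-trimethylbenzene-1,3-diol, via 2,4-dihydroxy-3,5,6-trimethylbenzoic acid 7 (not isolated)
Conditions: 2 M aq. NaOH, N2, reflux; then 6 M HCl, 60 °C
Reagents that add atoms: none
Why: Saponification followed by protodecarboxylation, in which acid 7 is protonated at its electron-rich ipso carbon and loses CO2 on warming, as β-resorcylic acids generally do, while inert gas protects the oxidisable resorcinol.

Step 4
Reactants: 8 2,4,5-trimethylbenzene-1,3-diol; 9 benzyl bromide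
Product: 10 3-(benzyloxy)-2,5,6-trimethylphenol (ring A phenol)
Conditions: BnBr (slight deficit), K2CO3, acetone, reflux
Reagents that add atoms: benzyl bromide 9, BrCc1ccccc1
Why: Williamson ether synthesis under steric control, since the C1 hydroxyl of 8 has an ortho hydrogen whereas the C3 hydroxyl lies between two methyl groups, so the open oxygen should be alkylated preferentially, the same bias that is used for mono-O-alkylation of trimethylhydroquinone.

Step 5
Reactants: 10 3-(benzyloxy)-2,5,6-trimethylphenol (the portion destined for ring B)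
Product: 11 3-(benzyloxy)-4-iodo-2,5,6-trimethylphenol
Conditions: N-iodosuccinimide, MeCN, 0 °C, dark
Reagents that add atoms: N-iodosuccinimide, O=C1CCC(=O)N1I
Why: Electrophilic aromatic iodination at the single C–H of the oxygenated ring, which is para to the free hydroxyl and ortho to the benzyloxy group (the benzyl phenyl ring is far less reactive), and the iodine also blocks the only nucleophilic ring carbon before the acylium-type esterification of step 8.

Step 6
Reactants: 6 methyl 2,4-dihydroxy-3,5,6-trimethylbenzoate (second portion); 9 benzyl bromide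
Product: 12 methyl 2,4-bis(benzyloxy)-3,5,6-trimethylbenzoate
Conditions: BnBr (excess), K2CO3, DMF, 70 °C
Reagents that add atoms: benzyl bromide 9, BrCc1ccccc1
Why: Double Williamson etherification, in which excess 9 in warm DMF alkylates both phenoxides, heat being needed for the hydrogen-bonded C2 hydroxyl, as is routine for β-orcinol carboxylates.

Step 7
Reactants: 12 methyl 2,4-bis(benzyloxy)-3,5,6-trimethylbenzoate
Product: 13 2,4-bis(benzyloxy)-3,5,6-trimethylbenzoic acid (ring C acid)
Conditions: KOH, aq. DMSO, 110 °C; then 2 M HCl
Reagents that add atoms: potassium hydroxide, [K+].[OH-]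
Why: Alkaline ester hydrolysis with poorly solvated hydroxide in aqueous DMSO, the usual remedy for di-ortho-substituted benzoates of the depside series, under which aryl benzyl ethers are inert.

Step 8
Reactants: 13 2,4-bis(benzyloxy)-3,5,6-trimethylbenzoic acid; 11 3-(benzyloxy)-4-iodo-2,5,6-trimethylphenol
Product: 15 3-(benzyloxy)-4-iodo-2,5,6-trimethylphenyl 2,4-bis(benzyloxy)-3,5,6-trimethylbenzoate (tri-O-benzyl C–B aryl iodide), via mixed trifluoroacetic anhydride 14 (not isolated)
Conditions: (CF3CO)2O, toluene, 0 °C to rt
Reagents that add atoms: none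
Why: Mixed-anhydride esterification with trifluoroacetic anhydride, in which the electron-rich di-ortho-substituted acid gives 14, which ionises towards a linear acylium ion able to reach the hindered phenol oxygen; this is the established way of forging depside bonds between fully substituted rings, and the aryl iodide and benzyl ethers tolerate it at room temperature.

Step 9
Reactants: 15 tri-O-benzyl C–B aryl iodide; 16 carbon monoxide; 10 3-(benzyloxy)-2,5,6-trimethylphenol (1.5 equiv)
Product: 17 3-(benzyloxy)-2,5,6-trimethylphenyl 2-(benzyloxy)-4-{[2,4-bis(benzyloxy)-3,5,6-trimethylbenzoyl]oxy}-3,5,6-trimethylbenzoate (tetra-O-benzyl thielavin Z8)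
Conditions: Pd2(dba)3 (5 mol%), Xantphos (12 mol%), CO (10 bar), Et3N, 4 Å MS, toluene, 100 °C
Reagents that add atoms: carbon monoxide 16, [C-]#[O+]
Why: Zerovalent palladium carrying Xantphos inserts into the ring B C1–I bond of 15, CO coordinates and migrates to give the aroyl-palladium iodide, the phenoxide formed from 10 and Et3N replaces iodide on the metal, and C–O reductive elimination releases 17 and returns the catalyst. This is the known palladium-catalysed aryloxycarbonylation of aryl iodides, applied here to two di-ortho-substituted partners. No ring is closed and no stereocentre is created, so only chemoselectivity is at stake. The aroyl path must beat direct diaryl ether formation, hydrodeiodination and C–H arylation of the neighbouring O-benzyl ring: CO pressure and the strain relief gained by the crowded aryl-palladium make insertion fast, the wide bite angle speeds the final reductive elimination, and a carboxylate-free amine base withholds the concerted metalation pathway. The substrates secure the rest, since 15 has one C–I bond, 10 offers the only free hydroxyl in the flask, and the existing C–B ester is shielded by four ortho substituents against transesterification. Molecular sieves keep water from intercepting the aroyl group as the acid.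

Step 10
Reactants: 17 tetra-O-benzyl thielavin Z8
Product: 18 thielavin Z8
Conditions: H2 (1 atm), 10% Pd/C, EtOAc–THF, rt
Reagents that add atoms: none
Why: Catalytic hydrogenolysis of the four aryl benzyl ethers under neutral conditions, which leaves both aryl ester bonds intact, a non-nucleophilic solvent excluding transesterification.

Compound list
1 | atraric acid (methyl 2,4-dihydroxy-3,6-dimethylbenzoate) | COC(=O)c1c(C)cc(O)c(C)c1O | starting material
2 | dichloromethyl methyl ether | COC(Cl)Cl | starting material
3 | methyl 5-[chloro(methoxy)methyl]-2,4-dihydroxy-3,6-dimethylbenzoate | COC(=O)c1c(C)c(C(Cl)OC)c(O)c(C)c1O | intermediate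
4 | methyl 5-formyl-2,4-dihydroxy-3,6-dimethylbenzoate | COC(=O)c1c(C)c(C=O)c(O)c(C)c1O | intermediate
5 | methyl 2,4-dihydroxy-5-(hydroxymethyl)-3,6-dimethylbenzoate | COC(=O)c1c(C)c(CO)c(O)c(C)c1O | intermediate
6 | methyl 2,4-dihydroxy-3,5,6-trimethylbenzoate | COC(=O)c1c(C)c(C)c(O)c(C)c1O | intermediate
7 | 2,4-dihydroxy-3,5,6-trimethylbenzoic acid | OC(=O)c1c(C)c(C)c(O)c(C)c1O | intermediate
8 | 2,4,5-trimethylbenzene-1,3-diol | Cc1cc(O)c(C)c(O)c1C | intermediate
9 | benzyl bromide | BrCc1ccccc1 | starting material
10 | 3-(benzyloxy)-2,5,6-trimethylphenol (ring A phenol) | Cc1cc(OCc2ccccc2)c(C)c(O)c1C | intermediate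
11 | 3-(benzyloxy)-4-iodo-2,5,6-trimethylphenol | Cc1c(I)c(OCc2ccccc2)c(C)c(O)c1C | intermediate
12 | methyl 2,4-bis(benzyloxy)-3,5,6-trimethylbenzoate | COC(=O)c1c(C)c(C)c(OCc2ccccc2)c(C)c1OCc3ccccc3 | intermediate
13 | 2,4-bis(benzyloxy)-3,5,6-trimethylbenzoic acid (ring C acid) | OC(=O)c1c(C)c(C)c(OCc2ccccc2)c(C)c1OCc3ccccc3 | intermediate
14 | 2,4-bis(benzyloxy)-3,5,6-trimethylbenzoic trifluoroacetic anhydride | O=C(OC(=O)C(F)(F)F)c1c(C)c(C)c(OCc2ccccc2)c(C)c1OCc3ccccc3 | intermediate
15 | 3-(benzyloxy)-4-iodo-2,5,6-trimethylphenyl 2,4-bis(benzyloxy)-3,5,6-trimethylbenzoate (tri-O-benzyl C–B aryl iodide) | Cc1c(I)c(OCc2ccccc2)c(C)c(OC(=O)c3c(C)c(C)c(OCc4ccccc4)c(C)c3OCc5ccccc5)c1C | intermediate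
16 | carbon monoxide | [C-]#[O+] | starting material
17 | tetra-O-benzyl thielavin Z8 | Cc1cc(OCc2ccccc2)c(C)c(OC(=O)c3c(C)c(C)c(OC(=O)c4c(C)c(C)c(OCc5ccccc5)c(C)c4OCc6ccccc6)c(C)c3OCc7ccccc7)c1C | intermediate
18 | thielavin Z8 (3-hydroxy-2,5,6-trimethylphenyl 4-[(2,4-dihydroxy-3,5,6-trimethylbenzoyl)oxy]-2-hydroxy-3,5,6-trimethylbenzoate) | Cc1cc(O)c(C)c(OC(=O)c2c(C)c(C)c(OC(=O)c3c(C)c(C)c(O)c(C)c3O)c(C)c2O)c1C | target

Total step count: 10. Longest linear sequence: 8 steps (1, 2, 3, 4, 5, 8, 9, 10).

Steps most likely to fail

Step 9. Capture of the crowded aroyl-palladium by the di-ortho-methyl phenoxide may be too slow, so that hydrodeiodination, hydrolysis of the aroyl species or catalyst decay take over. The fallback makes the two bonds separately and without palladium. Starting from 15, iodine–magnesium exchange with iPrMgCl·LiCl (THF, −20 °C) should give the arylmagnesium chloride F1, the doubly shielded depside ester being left alone at this temperature. CO2 and acidic work-up then give the C–B carboxylic acid F2. (CF3CO)2O in toluene converts it into the mixed trifluoroacetic anhydride F3, which acylates 10 at 0 °C, the low temperature holding ring acylation back. The route is rejoined at 17.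

Step 4. Discrimination between the two hydroxyl groups may be insufficient, and over-alkylation may consume material. The fallback differentiates the oxygens by deacylation instead of alkylation. Starting from 8, Ac2O in pyridine gives the diacetate F4. Controlled methanolysis (cat. K2CO3, MeOH, 0 °C) should remove the less hindered acetate first, as is known for trimethylhydroquinone diacetate, to give the monoacetate F5. Benzylation with 9 and K2CO3 in acetone gives the benzyl ether acetate F6, and full methanolysis (K2CO3, MeOH, rt) rejoins the route at 10.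

Step 7. Cleavage of the di-ortho-substituted methyl ester may stall, or forcing alkali may erode the benzyl ethers. The fallback builds the carboxyl group instead of unmasking it. Starting from 11, benzylation with 9 (K2CO3, DMF) gives the bis(benzyl) ether iodide F7. Exchange with iPrMgCl·LiCl (THF, 0 °C) gives the arylmagnesium chloride F8, and CO2 followed by acidic work-up rejoins the route at 13.

Further compounds
F1 | step 9 | arylmagnesium chloride of the tri-O-benzyl C–B depside (MgCl at ring B C1) | Cc1c([Mg]Cl)c(OCc2ccccc2)c(C)c(OC(=O)c3c(C)c(C)c(OCc4ccccc4)c(C)c3OCc5ccccc5)c1C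
F2 | step 9 | 2-(benzyloxy)-4-{[2,4-bis(benzyloxy)-3,5,6-trimethylbenzoyl]oxy}-3,5,6-trimethylbenzoic acid | Cc1c(C(=O)O)c(OCc2ccccc2)c(C)c(OC(=O)c3c(C)c(C)c(OCc4ccccc4)c(C)c3OCc5ccccc5)c1C
F3 | step 9 | mixed anhydride of F2 and trifluoroacetic acid | Cc1c(C(=O)OC(=O)C(F)(F)F)c(OCc2ccccc2)c(C)c(OC(=O)c3c(C)c(C)c(OCc4ccccc4)c(C)c3OCc5ccccc5)c1C
F4 | step 4 | 2,4,5-trimethyl-1,3-phenylene diacetate | CC(=O)Oc1cc(C)c(C)c(OC(C)=O)c1C
F5 | step 4 | 3-hydroxy-2,5,6-trimethylphenyl acetate | CC(=O)Oc1c(C)c(C)cc(O)c1C
F6 | step 4 | 3-(benzyloxy)-2,5,6-trimethylphenyl acetate | CC(=O)Oc1c(C)c(C)cc(OCc2ccccc2)c1C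
F7 | step 7 | 1,3-bis(benzyloxy)-4-iodo-2,5,6-trimethylbenzene | Cc1c(I)c(OCc2ccccc2)c(C)c(OCc3ccccc3)c1C
F8 | step 7 | [2,4-bis(benzyloxy)-3,5,6-trimethylphenyl]magnesium chloride | Cc1c([Mg]Cl)c(OCc2ccccc2)c(C)c(OCc3ccccc3)c1C
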